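**Strategy.** Ring C is cut at O1–C2 and C3–C4. Because O1 and C4 are ortho neighbours on ring A, ring A can be unmasked as an alkoxy o-quinone methide from a salicylaldehyde. Because the 2'-hydroxyl of ring B sits beside the C1'–C2 bond, a chiral phosphoric acid can hold the matching 2-vinylphenol by hydrogen bonding. One catalytic asymmetric hetero-Diels–Alder reaction therefore joins both halves, closes ring C and sets C2 (S), with a transient cis C4 methoxy centre that is later oxidised to the ketone. The precursors are a monophenolic bis-silyl diprenyl salicylaldehyde and a chromene-fused 2-vinylphenol.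

Key step: step 5

Remarks on the chemistry:
- Flavanone numbering is used for all flavan-type compounds (O1, C2, C3, C4, ring A = C4a–C8a, ring B primed, ring C the pyran ring).
- The descriptors (2S,4S) of the cycloadduct were checked by the CIP rules and correspond to the 2,4-cis isomer; the target is (2S).
- Assumption: the sense of induction of the phosphoric acid cannot be assigned in advance. The (R)-catalyst is written; its mirror image would be used if the first run favours the (2R,4R) series.
- Design choices: the vinyl group is installed directly by cross-coupling on the bromochromenol, and the 2'-hydroxyl is silylated right after the cycloaddition, before C4 is ionised and oxidised.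

**Step 1**
Reactants: 1 2,4,6-trihydroxybenzaldehyde; 2 prenyl bromide (2.2 equiv)
Product: 3 2,4,6-trihydroxy-3,5-bis(3-methylbut-2-enyl)benzaldehyde
Conditions: 10% aq KOH, 0 °C to rt
Reagents that add atoms: none
Why: Direct C-alkylation of an acylphloroglucinol polyphenoxide in water, where hydrogen bonding to the oxygens steers the allylic bromide to the two free ring carbons C3 and C5; mono-, geminal di- and O-prenylated material would be removed by chromatography, and no stereocentre is formed.

**Step 2**
Reactants: 3 2,4,6-trihydroxy-3,5-bis(3-methylbut-2-enyl)benzaldehyde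
Product: 4 2-hydroxy-4,6-bis(tert-butyldimethylsilyloxy)-3,5-bis(3-methylbut-2-enyl)benzaldehyde
Conditions: TBSCl (2.1 equiv), imidazole, DMF, 0 °C to rt
Reagents that add atoms: tert-butyldimethylsilyl chloride, CC(C)(C)[Si](C)(C)Cl
Why: Chelation-controlled phenol silylation: the hydroxyl that stays hydrogen-bonded to the formyl group is the least reactive of the three, so the two silyl groups should end up on O4 and on one of the two equivalent ortho oxygens (O6), which leaves the single free ortho phenol needed for quinone methide formation and ensures that the later cycloadduct carries no free phenol beside C4.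

**Step 3**
Reactants: 5 4-bromoresorcinol; 6 3-methylbut-2-enal
Product: 7 6-bromo-2,2-dimethyl-2H-chromen-7-ol
Conditions: ethylenediammonium diacetate (10 mol %), toluene, reflux
Reagents that add atoms: none
Why: Amine-catalysed chromenylation (Knoevenagel-type C-alkylation, dehydration to a dienone, oxa-6π electrocyclisation); the iminium ion should attack C6 of 5, para to one hydroxyl and ortho to the other as in Pechmann condensations of 4-haloresorcinols, while bromine blocks C4 and the crowded C2 between the hydroxyls reacts more slowly, so the linear 6-bromo-7-hydroxy chromene is expected.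

**Step 4**
Reactants: 7 6-bromo-2,2-dimethyl-2H-chromen-7-ol; 8 vinylboronic acid pinacol ester
Product: 9 2,2-dimethyl-6-vinyl-2H-chromen-7-ol
Conditions: Pd(OAc)2 (3 mol %), SPhos (6 mol %), K3PO4, dioxane/H2O 4:1, 80 °C, BHT (trace)
Reagents that add atoms: none
Why: Suzuki–Miyaura vinylation, in which the electron-rich biarylphosphine allows oxidative addition to the electron-rich bromophenol, transmetalation of the vinylboronate should outpace any Heck reaction of the hindered chromene alkene, and the radical inhibitor protects the vinylphenol from polymerisation.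

**Step 5**
Reactants: 4 2-hydroxy-4,6-bis(tert-butyldimethylsilyloxy)-3,5-bis(3-methylbut-2-enyl)benzaldehyde; 9 2,2-dimethyl-6-vinyl-2H-chromen-7-ol
Product: 12 (2S,4S)-5,7-bis(tert-butyldimethylsilyloxy)-2-(7-hydroxy-2,2-dimethyl-2H-chromen-6-yl)-4-methoxy-6,8-bis(3-methylbut-2-enyl)chroman, via dimethyl acetal 10 (not isolated), via methoxy o-quinone methide 11 (not isolated)
Conditions: HC(OMe)3 (1.5 equiv), (R)-TRIP [(R)-3,3'-bis(2,4,6-triisopropylphenyl)-1,1'-binaphthyl-2,2'-diyl hydrogen phosphate] (10 mol %), 4 Å MS, toluene, 0 °C; then 9 (1.2 equiv), −40 °C; Et3N quench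
Reagents that add atoms: trimethyl orthoformate, COC(OC)OC
Why: Proposed new method: the acid and the orthoformate should turn 4 into acetal 10, which ionises to the E-configured methoxy o-quinone methide 11 (stabilised by the three oxygens of ring A); the nucleophilic terminal carbon of 9 then attacks the methide carbon (C3–C4) while the carbonyl oxygen of 11 captures the developing benzylic cation (O1–C2) in a concerted but asynchronous inverse-demand hetero-Diels–Alder reaction. The closest known reaction types are the chiral phosphoric acid catalysed [4+2] cycloaddition of o-quinone methides from o-hydroxybenzyl alcohols with o-hydroxystyrenes, which gives 2-arylchromans, and the racemic Lewis acid catalysed union of salicylaldehydes, orthoformates and alkenes to 4-alkoxychromans; an alkoxy quinone methide under chiral Brønsted acid control has no direct precedent. Ring C closes in the [4+2] mode, which in the stepwise limit is a 6-exo-trig capture of the ring B quinone methide cation by O1. C2 is set by the catalyst, whose phosphate holds the carbonyl oxygen of 11 through its acidic proton and the hydroxyl of 9 (the later 2'-OH) through its P=O group and so exposes one face of the vinyl group, whereas C4 is set relative to C2 by the endo transition state of the E-methide, which places methoxy and aryl cis and diequatorial. The step needs enantiofacial control (the two hydrogen bonds), head-to-tail regiochemistry (given by the polarity of both partners), reaction at the vinyl group instead of the chromene or prenyl alkenes (only the vinyl group is terminal, conjugated to the bound hydroxyl and free of the neopentyl-type hindrance at the chromene C3) and no re-ionisation at C4 or C2 afterwards (no free phenol is left beside C4, low temperature, amine quench before warming).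

**Step 6**
Reactants: 12 (2S,4S)-5,7-bis(tert-butyldimethylsilyloxy)-2-(7-hydroxy-2,2-dimethyl-2H-chromen-6-yl)-4-methoxy-6,8-bis(3-methylbut-2-enyl)chroman
Product: 13 (2S,4S)-5,7-bis(tert-butyldimethylsilyloxy)-2-[7-(tert-butyldimethylsilyloxy)-2,2-dimethyl-2H-chromen-6-yl]-4-methoxy-6,8-bis(3-methylbut-2-enyl)chroman
Conditions: TBSCl, imidazole, DMF, rt
Reagents that add atoms: tert-butyldimethylsilyl chloride, CC(C)(C)[Si](C)(C)Cl
Why: Standard phenol silylation under basic conditions that leave the benzylic methyl ether and both stereocentres untouched; it removes the only internal nucleophile that could trap C4 as a bridged ether on ionisation and keeps a free electron-rich phenol away from the later oxidant.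

**Step 7**
Reactants: 13 (2S,4S)-5,7-bis(tert-butyldimethylsilyloxy)-2-[7-(tert-butyldimethylsilyloxy)-2,2-dimethyl-2H-chromen-6-yl]-4-methoxy-6,8-bis(3-methylbut-2-enyl)chroman
Product: 14 (2S)-5,7-bis(tert-butyldimethylsilyloxy)-2-[7-(tert-butyldimethylsilyloxy)-2,2-dimethyl-2H-chromen-6-yl]-6,8-bis(3-methylbut-2-enyl)chroman-4-ol (mixture of C4 epimers)
Conditions: PPTS (0.2 equiv), THF/H2O 5:1, 35 °C
Reagents that add atoms: water, O
Why: SN1 solvolysis of a benzylic ether, as in acid exchange at C4 of 4-alkoxyflavans: C4 should ionise much more readily than C2 because its cation is stabilised by the three oxygens of ring A and methanol is the leaving group, water captures the cation, the loss of C4 configuration is irrelevant since this centre is oxidised next, and aryl silyl ethers and silyl-flanked prenyl groups tolerate the mild acid.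

**Step 8**
Reactants: 14 (2S)-5,7-bis(tert-butyldimethylsilyloxy)-2-[7-(tert-butyldimethylsilyloxy)-2,2-dimethyl-2H-chromen-6-yl]-6,8-bis(3-methylbut-2-enyl)chroman-4-ol
Product: 15 (2S)-5,7-bis(tert-butyldimethylsilyloxy)-2-[7-(tert-butyldimethylsilyloxy)-2,2-dimethyl-2H-chromen-6-yl]-6,8-bis(3-methylbut-2-enyl)chroman-4-one
Conditions: Dess–Martin periodinane, pyridine, CH2Cl2, 0 °C to rt
Reagents that add atoms: none
Why: Dess–Martin oxidation of a secondary benzylic alcohol under buffered, non-enolising conditions should converge both C4 epimers on one ketone and leave C2, the alkenes and the silyl ethers alone.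

**Step 9**
Reactants: 15 (2S)-5,7-bis(tert-butyldimethylsilyloxy)-2-[7-(tert-butyldimethylsilyloxy)-2,2-dimethyl-2H-chromen-6-yl]-6,8-bis(3-methylbut-2-enyl)chroman-4-one
Product: 16 euchrenone a3, (2S)-5,7-dihydroxy-2-(7-hydroxy-2,2-dimethyl-2H-chromen-6-yl)-6,8-bis(3-methylbut-2-enyl)chroman-4-one
Conditions: HF·pyridine, pyridine, THF, 0 °C to rt
Reagents that add atoms: none
Why: Fluoride cleavage of the three aryl silyl ethers in a weakly acidic buffered medium, which avoids the phenoxide- or enolate-driven opening of ring C to the chalcone that would racemise C2 and is too weak an acid to cyclise the prenyl groups onto the freed phenols.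

**Compound list**

1 | 2,4,6-trihydroxybenzaldehyde | O=Cc1c(O)cc(O)cc1O | starting material
2 | prenyl bromide (1-bromo-3-methylbut-2-ene) | CC(C)=CCBr | starting material
3 | 2,4,6-trihydroxy-3,5-bis(3-methylbut-2-enyl)benzaldehyde | O=Cc1c(O)c(CC=C(C)C)c(O)c(CC=C(C)C)c1O | intermediate
4 | 2-hydroxy-4,6-bis(tert-butyldimethylsilyloxy)-3,5-bis(3-methylbut-2-enyl)benzaldehyde | O=Cc1c(O)c(CC=C(C)C)c(O[Si](C)(C)C(C)(C)C)c(CC=C(C)C)c1O[Si](C)(C)C(C)(C)C | intermediate
5 | 4-bromoresorcinol | Oc1ccc(Br)c(O)c1 | starting material
6 | 3-methylbut-2-enal | CC(C)=CC=O | starting material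
7 | 6-bromo-2,2-dimethyl-2H-chromen-7-ol | Brc1cc2c(cc1O)OC(C)(C)C=C2 | intermediate
8 | vinylboronic acid pinacol ester | C=CB1OC(C)(C)C(C)(C)O1 | starting material
9 | 2,2-dimethyl-6-vinyl-2H-chromen-7-ol | C=Cc1cc2c(cc1O)OC(C)(C)C=C2 | intermediate
10 | dimethyl acetal of 4 | COC(OC)c1c(O)c(CC=C(C)C)c(O[Si](C)(C)C(C)(C)C)c(CC=C(C)C)c1O[Si](C)(C)C(C)(C)C | intermediate (not isolated)
11 | (E)-methoxy o-quinone methide, 6-(methoxymethylidene)-3,5-bis(tert-butyldimethylsilyloxy)-2,4-bis(3-methylbut-2-enyl)cyclohexa-2,4-dien-1-one | CO/C=C1/C(=O)C(CC=C(C)C)=C(O[Si](C)(C)C(C)(C)C)C(CC=C(C)C)=C1O[Si](C)(C)C(C)(C)C | intermediate (not isolated)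
12 | (2S,4S)-5,7-bis(tert-butyldimethylsilyloxy)-2-(7-hydroxy-2,2-dimethyl-2H-chromen-6-yl)-4-methoxy-6,8-bis(3-methylbut-2-enyl)chroman (2,4-cis) | CC(C)=CCc1c(O[Si](C)(C)C(C)(C)C)c(CC=C(C)C)c2c(c1O[Si](C)(C)C(C)(C)C)[C@@H](OC)C[C@@H](c1cc3c(cc1O)OC(C)(C)C=C3)O2 | intermediate
13 | (2S,4S)-5,7-bis(tert-butyldimethylsilyloxy)-2-[7-(tert-butyldimethylsilyloxy)-2,2-dimethyl-2H-chromen-6-yl]-4-methoxy-6,8-bis(3-methylbut-2-enyl)chroman | CC(C)=CCc1c(O[Si](C)(C)C(C)(C)C)c(CC=C(C)C)c2c(c1O[Si](C)(C)C(C)(C)C)[C@@H](OC)C[C@@H](c1cc3c(cc1O[Si](C)(C)C(C)(C)C)OC(C)(C)C=C3)O2 | intermediate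
14 | (2S)-5,7-bis(tert-butyldimethylsilyloxy)-2-[7-(tert-butyldimethylsilyloxy)-2,2-dimethyl-2H-chromen-6-yl]-6,8-bis(3-methylbut-2-enyl)chroman-4-ol, C4 epimers | CC(C)=CCc1c(O[Si](C)(C)C(C)(C)C)c(CC=C(C)C)c2c(c1O[Si](C)(C)C(C)(C)C)C(O)C[C@@H](c1cc3c(cc1O[Si](C)(C)C(C)(C)C)OC(C)(C)C=C3)O2 | intermediate
15 | (2S)-5,7-bis(tert-butyldimethylsilyloxy)-2-[7-(tert-butyldimethylsilyloxy)-2,2-dimethyl-2H-chromen-6-yl]-6,8-bis(3-methylbut-2-enyl)chroman-4-one | CC(C)=CCc1c(O[Si](C)(C)C(C)(C)C)c(CC=C(C)C)c2c(c1O[Si](C)(C)C(C)(C)C)C(=O)C[C@@H](c1cc3c(cc1O[Si](C)(C)C(C)(C)C)OC(C)(C)C=C3)O2 | intermediate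
16 | euchrenone a3, (2S)-5,7-dihydroxy-2-(7-hydroxy-2,2-dimethyl-2H-chromen-6-yl)-6,8-bis(3-methylbut-2-enyl)chroman-4-one | CC(C)=CCc1c(O)c(CC=C(C)C)c2c(c1O)C(=O)C[C@@H](c1cc3c(cc1O)OC(C)(C)C=C3)O2 | target

**Totals**

Total step count: 9.
Longest linear sequence: 7 steps (steps 1, 2, 5, 6, 7, 8, 9 from 1; the branch from 5 through steps 3, 4, 5–9 is equally long).

**Steps most likely to fail**

1. Step 5. The weak acid may not ionise the hindered, chelated aldehyde or its acetal at the temperature needed for selectivity. A loosely ion-paired background addition may erode enantiofacial selectivity. The product may re-ionise at C4 or C2, and the chromene alkene or the aromatic C8 position of the vinylphenol may compete with the vinyl group.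
   Fallback, known chemistry only: ring C is built at the ketone oxidation level by aldol addition and intramolecular etherification, and the enantiomers are separated. It sets out from 4 and 7 and comes back at 15.
   - From 4, addition of MeMgBr (THF, 0 °C) should give the benzylic alcohol F1, and MnO2 oxidation the 2-hydroxyacetophenone F2.
   - From 7, silylation (TBSCl, imidazole) should give the aryl bromide F3, and bromine–lithium exchange (t-BuLi, THF, −78 °C) with DMF quench the aldehyde F4.
   - The dilithium phenoxide–enolate of F2 (LiN(SiMe3)2, THF, −78 °C, quenched cold to forestall silyl migration) adds to F4 to give the racemic β-hydroxy ketone F5.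
   - Mitsunobu cyclodehydration (PPh3, DIAD) closes ring C through O1 to the racemic flavanone, that is 15 together with its (2R)-enantiomer F6.
   - Chromatography on a chiral stationary phase returns 15, from which step 9 follows.

2. Step 7. Methanol may be lost by elimination across C3–C4 to the flav-3-ene instead of by substitution. The acid may ionise the O1–C2 benzylic ether and erode the C2 configuration, or an aryl silyl group may be lost.
   Fallback: oxidative instead of solvolytic removal of the methoxy group, setting out from 13 and coming back at 15 without passing through 14. DDQ in wet, buffered CH2Cl2 at 0 °C should abstract the C4 hydride, the most hydridic C–H since it is flanked by the methoxy group and ring A. Hydration of the oxocarbenium ion and collapse of the hemiketal then give ketone 15 directly. No new compound is made.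

3. Step 1. O-alkylation may compete with C-alkylation, and mono-alkylation or geminal over-alkylation with dearomatisation may leave little of the 3,5-dialkylated product.
   Fallback: the two prenyl groups are introduced by sigmatropic rearrangement and olefin metathesis, setting out from 1 and coming back at 3.
   - Bis-O-allylation of 1 (allyl bromide, K2CO3, acetone) should give the diallyl ether F7.
   - Heating (N,N-diethylaniline, 190 °C) brings about a double aromatic Claisen rearrangement, with a Cope shift to the para position where the ortho site is taken, to the 3,5-diallyl compound F8.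
   - Cross-metathesis with 2-methylbut-2-ene (second-generation Grubbs catalyst, CH2Cl2, 40 °C) converts both allyl groups into prenyl groups and gives 3.

**Further compounds**

F1 | step 5 | 1-[2-hydroxy-4,6-bis(tert-butyldimethylsilyloxy)-3,5-bis(3-methylbut-2-enyl)phenyl]ethanol (racemic) | CC(O)c1c(O)c(CC=C(C)C)c(O[Si](C)(C)C(C)(C)C)c(CC=C(C)C)c1O[Si](C)(C)C(C)(C)C
F2 | step 5 | 1-[2-hydroxy-4,6-bis(tert-butyldimethylsilyloxy)-3,5-bis(3-methylbut-2-enyl)phenyl]ethanone | CC(=O)c1c(O)c(CC=C(C)C)c(O[Si](C)(C)C(C)(C)C)c(CC=C(C)C)c1O[Si](C)(C)C(C)(C)C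
F3 | step 5 | (6-bromo-2,2-dimethyl-2H-chromen-7-yl)oxy(tert-butyl)dimethylsilane | CC(C)(C)[Si](C)(C)Oc1cc2c(cc1Br)C=CC(C)(C)O2
F4 | step 5 | 7-(tert-butyldimethylsilyloxy)-2,2-dimethyl-2H-chromene-6-carbaldehyde | CC(C)(C)[Si](C)(C)Oc1cc2c(cc1C=O)C=CC(C)(C)O2
F5 | step 5 | 1-[2-hydroxy-4,6-bis(tert-butyldimethylsilyloxy)-3,5-bis(3-methylbut-2-enyl)phenyl]-3-hydroxy-3-[7-(tert-butyldimethylsilyloxy)-2,2-dimethyl-2H-chromen-6-yl]propan-1-one (racemic) | O=C(CC(O)c1cc2c(cc1O[Si](C)(C)C(C)(C)C)OC(C)(C)C=C2)c1c(O)c(CC=C(C)C)c(O[Si](C)(C)C(C)(C)C)c(CC=C(C)C)c1O[Si](C)(C)C(C)(C)C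
F6 | step 5 | (2R)-enantiomer of 15 | CC(C)=CCc1c(O[Si](C)(C)C(C)(C)C)c(CC=C(C)C)c2c(c1O[Si](C)(C)C(C)(C)C)C(=O)C[C@H](c1cc3c(cc1O[Si](C)(C)C(C)(C)C)OC(C)(C)C=C3)O2
F0 | step 7 | none | none
F7 | step 1 | 2,4-bis(allyloxy)-6-hydroxybenzaldehyde | O=Cc1c(O)cc(OCC=C)cc1OCC=C
F8 | step 1 | 3,5-diallyl-2,4,6-trihydroxybenzaldehyde | O=Cc1c(O)c(CC=C)c(O)c(CC=C)c1O
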